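I followed the J.

in all of them: D 1.2 mM (held)
- dusk: J 6.8 mM; Q 0.20 mM; run made earlier
- midnight: J 77 mM; Q 0.20 mM; run made earlier
- ash: J 8.0 mM; Q 0.60 mM; time 1.5 h
- alder: J 28 mM; Q 0.20 mM; time 1.5 h
- elm: J 20 mM; Q 0.40 mM; time 1.5 h
- maple: J 120 mM; Q 0.050 mM; time 1.5 h
- birch: J 80 mM; Q 0.060 mM; time 1.5 h

| run | time / min | G / % |
|---|---|---|
| dusk | 3.00 | 33.9 |
| dusk | 10.0 | 73.0 |
| dusk | 20.0 | 84.7 |
| dusk | 25.0 | 86.2 |
| dusk | 40.0 | 86.3 |
| dusk | 50.0 | 86.3 |
| dusk | 60.0 | 86.2 |
| midnight | 5.00 | 15.6 |
| midnight | 8.00 | 24.6 |
| midnight | 12.0 | 35.8 |
| midnight | 20.0 | 55.3 |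
| midnight | 25.0 | 64.5 |
| midnight | 40.0 | 80.4 |
| midnight | 60.0 | 82.8 |

(readings scatter by 0.3 percentage points)

* the flasks put in order of amount of G, in percent of the J charged, best first, at 1.5 h (ash / alder / elm / maple / birch)
* the same order at 20 min (ash / alder / elm / maple / birch)
* the amount of G, in percent of the J charged of the flask you put first, at 1.5 h
* the amount of G, in percent of the J charged of the flask you put last, at 1.5 h

- at the start none of X is dissolved
- the analysis behind the earlier runs scatters by 0.3 percentage points, standard deviation
- reactions considered so far: J + X + Q -> Q + G; 2 Q -> E; J + X -> Z; D <-> X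
- no earlier run changes the charge of Q; that part of a forecast is a guess

I kept a ledger with three entries for each mole of J charged: G, Z, or still in the flask. Both ways out use one J and one X, so cJ and cX cancel from the ratio of their rates, and G grows against Z in proportion to cQ. I froze cQ at its charge. Dusk levelled off at 86.3% G, and taking its J as used up I gave the remaining 13.7% to Z, so at 0.20 mM of Q I read 0.0317 mM as the split level, the cQ at which G and Z grow equally. With cQ frozen, the share of J going to G, the selectivity, is then cQ divided by cQ plus the split level. That put ash at 95.0% and maple at 61.2%, and it ranked the flasks by falling cQ.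

The freeze is imperfect: the reactions considered include the loss of Q to E. Midnight reached 82.8% at its last reading, less than dusk, and read the same way it gives a split level of 0.0415 mM. On that figure maple falls to 54.6%, so I expected it between my two values.

For the third entry, midnight's G rose from 15.6% to 55.3% between 5.00 min and 20.0 min. Divided by its last share, that means J leaving at 2.46 mM min⁻¹. I took that pace over to maple, though midnight held more Q; on that assumption maple's J needs 48.8 min, less than the 1.5 h allowed, so I closed that entry as small. By 20 min the same pace spends 41.0% of maple's J and 61.5% of birch's, so I kept maple behind birch there too.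

The forecast gave ash > elm > alder > birch > maple at 1.5 h and ash > elm > alder > birch > maple at 20 min, with 94% for the first flask and 58% for the last, on the ground that “with J essentially consumed by 1.5 h, yield follows selectivity, set by Q”. My ash stood a little higher.

The flasks came out as ash > elm > alder > birch > maple at 1.5 h and ash > elm > alder > birch > maple at 20 min, with ash at 94.5% and maple at 58.8%, against my 95.0% and 61.2%.

    J + X + Q → Q + G (k = 16000 L² mol⁻² s⁻¹)
    2 Q → E (k = 1.00 L mol⁻¹ s⁻¹)
    J + X → Z (k = 0.460 L mol⁻¹ s⁻¹)
    D ⇌ X, rate k4*(csat - [X]) (kL = 0.0460 s⁻¹)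

A neighbour, like ash but charged with 0.15 mM of Q, goes through the same ledger: the split level gives it 82.6% G. That flask ended with 82.3% G, 17.7% Z and 0% of its J at 1.50 h.

The earlier runs and the new flask are simulated from invented constants; noise was put on by code.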